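**Retrosynthetic overview**

1. Numbering (elemane): ring C5–C10 with quaternary C10 (C14 = its CH3), oxirane C1–C2 on C10, acrolein unit C4(=C15)–C3 on C5, lactone C11(=C13)–C12 from C7 to the oxygen on C8; β = ring face of C14. Endgame: 9-O-angeloylation and Si–O cleavage; the enal and the α-methylene lactone both come from two identical CH2CO2Me arms on C5 and C7 (double methylenation, reduction, MnO2), the free 8-OH deciding which arm lactonises.
2. Oxirane from a C1 ketone: 1,3-syn reduction directed by the 9α-OH, closure onto C2, hydrolytic kinetic resolution to the single enantiomer.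
3. Key disconnection: cyclohexane C5–C10 plus γ-lactone from the exo-epoxide of an 8-oxabicyclo[3.2.1]octene; its seven-membered carbocycle C1–C10–C9–C8–C7–C6–C5 contracts by a 1,2-shift of C5 from C1 to C10.
4. Enabling feature: C8–O and C1 stand 1,4 across C9–C10, so one oxygen can bridge them; C10 is the only fully substituted ring carbon and lies between O-bearing C9 and C1. In the bridged frame the C1–C5 bond is antiperiplanar to the exo C10–O bond and the bridge oxygen on C1 stabilises the cation.
5. Ring order: furan (bought) → oxabicycle by [4+3] of furan 3 with the oxyallyl cation from 5 → oxirane at C9–C10 → cyclohexane and γ-lactone (key step) → oxirane at C1–C2.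

Key step: step 6

Assumption: the cycloaddition is not enantioselective, so 7–14 are racemates; their SMILES show the enantiomer that is kept in step 10.

**Route**

Step 1
Reactants: 1 methyl 3-methylfuran-2-carboxylate
Product: 2 (3-methylfuran-2-yl)methanol
Conditions: LiAlH4, Et2O, 0 °C
Reagents that add atoms: none
Why: Hydride reduction of the ester to the primary alcohol (LiAlH4 reduction); no stereocentre is involved.

Step 2
Reactants: 2 (3-methylfuran-2-yl)methanol
Product: 3 2-[(benzyloxy)methyl]-3-methylfuran
Conditions: NaH, BnBr, Bu4NI (cat.), THF, 0 °C to rt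
Reagents that add atoms: benzyl bromide, BrCc1ccccc1
Why: Williamson ether synthesis gives a benzyl ether that should survive the cationic and oxidative steps and is removed by hydrogenolysis in step 8 before any C=C bond is present.

Step 3
Reactants: 4 dimethyl 4-oxoheptanedioate
Product: 5 dimethyl 3,5-dibromo-4-oxoheptanedioate (meso/dl mixture)
Conditions: Br2 (2 equiv), HBr (cat.), CH2Cl2, 0 °C to rt
Reagents that add atoms: bromine, BrBr
Why: Acid-catalysed α,α'-dibromination of the ketone through its enols (the ketone α-CH2 groups enolise far more readily than the ester α-CH2 groups); the diastereomer mixture does not matter because both stereocentres are lost in step 4.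

Step 4
Reactants: 3 2-[(benzyloxy)methyl]-3-methylfuran; 5 dimethyl 3,5-dibromo-4-oxoheptanedioate
Product: 7 racemic dimethyl 2,2'-[1-(benzyloxymethyl)-7-methyl-3-oxo-8-oxabicyclo[3.2.1]oct-6-ene-2,4-diyl]diacetate with both arms equatorial (trans to the oxygen bridge), via oxyallyl cation 6 (not isolated)
Conditions: NaI, Cu, MeCN, 0 °C to rt; then DBU (cat.), CH2Cl2, rt
Reagents that add atoms: none
Why: Reductive debromination gives oxyallyl cation 6, which adds across the two α-carbons of the furan in a [4+3] cycloaddition (symmetrical cation, so one constitution only), and the compact transition state together with DBU equilibration of the two ketone α-centres should funnel all isomers to the diequatorial adduct, fixing the relative configuration of C5, C7, C8 and the bridgehead C1.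

Step 5
Reactants: 7 racemic [4+3] adduct
Product: 8 racemic 6,7-exo-epoxide of 7 (oxirane oxygen on the side of the oxygen bridge)
Conditions: mCPBA, NaHCO3, CH2Cl2, 0 °C
Reagents that add atoms: mCPBA, O=C(OO)c1cccc(Cl)c1
Why: Prilezhaev epoxidation of the strained trisubstituted alkene from the exo face (the endo face is covered by the three-carbon bridge), which places the oxygen at C9 and C10 cis to the bridge oxygen; the ketone should be much slower in Baeyer–Villiger oxidation.

Step 6
Reactants: 8 racemic exo-epoxide
Product: 10 racemic keto lactone (6-oxocyclohexane with trans-fused γ-lactone 7β-CH2C(=O)O-8α, 5β-CH2CO2Me, 9α-OH, 10β-CH3 and 10α-C(=O)CH2OBn), via bicyclic hemiketal 9 (not isolated)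
Conditions: Sc(OTf)3 (10 mol %), H2O (2 equiv), CH2Cl2, −20 °C to rt; then TsOH·H2O (10 mol %), 40 °C
Reagents that add atoms: water, O
Why: Sc(OTf)3 activates the oxirane, the tertiary C10–O bond ionises and the antiperiplanar ring bond C1–C5 shifts from C1 to C10 while the bridge oxygen turns C1 into a tertiary oxocarbenium ion, which water captures as hemiketal 9 (Wagner–Meerwein/semipinacol 1,2-shift). The closest known reaction type is the acid-promoted rearrangement of exo-epoxides of oxygen-bridged bicycles (7-oxanorbornane epoxides) and the semipinacol rearrangement of 2,3-epoxy alcohol derivatives. The shift contracts the seven-membered carbocycle to the cyclohexane C5–C10 (closure by suprafacial 1,2-migration, C1 leaving the ring as the future ketone carbon), and on warming with TsOH the hemiketal opens and the freed 8α-OH closes the trans-fused γ-lactone on the C7 arm by 5-exo-trig acyl substitution. C10 becomes quaternary with inversion (C5 enters anti to the departing oxygen), so C1 ends cis to the 9α-oxygen and C14 trans to it; C8 and C9 keep the α-oxygens given by the bridge and the exo-epoxide, and C5 and C7 keep their β-arms (retention at the migrating carbon). The step needs ionisation at C10 and not at C9 (tertiary against secondary centre), migration of the ring bond and not of CH2OBn (only C1–C5 is antiperiplanar in the rigid bicycle) and no capture by outside nucleophiles (the backside of C10 is the concave endo face); C6 is kept as the ketone because an endo oxygen there would attack C10 across the ring.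

Step 7
Reactants: 10 racemic keto lactone
Product: 11 racemic diol (as 10 with the side-chain ketone reduced to (1R*)-CH(OH)CH2OBn, 1,3-syn to the 9α-OH)
Conditions: Et2BOMe, THF–MeOH (4:1), −78 °C; NaBH4; AcOH, then MeOH (evaporation)
Reagents that add atoms: none
Why: Narasaka–Prasad reduction, in which the 9α-OH is bound as a diethylborinate that chelates the C1 ketone (six-membered chelate fused to the chair locked by the trans-lactone) and external hydride adds axially to give the 1,3-syn diol with C1 in the R configuration; the unchelated, hindered C6 ketone should survive at −78 °C.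

Step 8
Reactants: 11 racemic diol
Product: 12 racemic triol (as 11 with CH2OH in place of CH2OBn)
Conditions: H2 (1 atm), Pd/C, EtOAc, rt
Reagents that add atoms: none
Why: Hydrogenolysis of the benzyl ether; ketone, lactone, ester and all stereocentres should be untouched and no C=C bond is present yet.

Step 9
Reactants: 12 racemic triol
Product: 14 racemic oxirane (1,2-diol of 12 closed to the (1R*)-oxirane on C10; 9α-OH free), via primary tosylate 13 (not isolated)
Conditions: TsCl, Bu2SnO (5 mol %), Et3N, CH2Cl2, 0 °C; then DBU, rt
Reagents that add atoms: none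
Why: Tin-catalysed sulfonylation is selective for the primary hydroxyl of the 1,2-diol and DBU then closes the oxirane by intramolecular Williamson displacement (3-exo-tet) in which the C1–O bond is not broken, so C1 keeps the configuration set in step 7.

Step 10
Reactants: 14 racemic oxirane
Product: 15 (1R)-oxirane, single enantiomer of 14
Conditions: (R,R)-(salen)Co(OAc) (2 mol %; salen = N,N'-bis(3,5-di-tert-butylsalicylidene)cyclohexane-1,2-diamine dianion, trivalent cobalt), H2O (0.55 equiv), THF, 0 °C to rt
Reagents that add atoms: none
Why: Hydrolytic kinetic resolution of the terminal oxirane, in which the catalyst hydrolyses the (1S)-enantiomer to the triol and leaves the (1R)-enantiomer, so the absolute configuration of all stereocentres is fixed here; the (R,R)-complex is chosen as the antipode taken to leave the (R)-oxirane of simple alkyl oxiranes, and the (S,S)-complex is used if that correlation proves reversed.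

Step 11
Reactants: 15 (1R)-oxirane
Product: 18 6β-O-triethylsilyl ether with free 9α-OH (lactone and methyl ester arm intact), via trimethylsilyl ether 16 (not isolated), via bis-silyl ether 17 (not isolated)
Conditions: 1-(trimethylsilyl)imidazole, CH2Cl2, rt; then LiBH(s-Bu)3, THF, −78 °C; then Et3SiOTf, 2,6-lutidine, −78 °C; then citric acid, MeOH, 0 °C
Reagents that add atoms: triethylsilyl trifluoromethanesulfonate, CC[Si](CC)(CC)OS(=O)(=O)C(F)(F)F
Why: Bulky-hydride ketone reduction with in situ silylation: the 9-OH is first masked as a labile trimethylsilyl ether, hydride then reaches C6 along the equatorial trajectory from the α-face (the axial β-approach is blocked by the syn-axial C14 methyl), the axial 6β-alkoxide is trapped as its triethylsilyl ether before it can lactonise on the C5 arm, and mild acid methanolysis removes only the trimethylsilyl group.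

Step 12
Reactants: 18 6β-O-triethylsilyl ether
Product: 20 bis-methylene compound (α-methylene γ-lactone at C11 and methyl 2-substituted acrylate at C4), via bis-Mannich base 19 (not isolated)
Conditions: LiN(i-Pr)2 (3.3 equiv), THF, −78 °C; CH2=NMe2 I, −78 °C to rt; then MeI, THF–MeOH, rt; then aq. NaHCO3
Reagents that add atoms: dimethylmethyleneammonium iodide, C=[N+](C)C.[I-]
Why: Eschenmoser methylenation on both arms at once: deprotonation of the 9-OH and of the lactone and ester α-CH2 groups, Mannich reaction of both enolates with the iminium salt and Hofmann-type elimination of the quaternised amines install the two exocyclic methylenes; no stereocentre remains at C11 or C4.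

Step 13
Reactants: 20 bis-methylene compound
Product: 21 tetraol (7β-C(=CH2)CH2OH, 5β-C(=CH2)CH2OH, 8α-OH, 9α-OH, 6β-OSiEt3, oxirane)
Conditions: i-Bu2AlH (7 equiv), CH2Cl2, −78 °C; aq. KNaC4H4O6
Reagents that add atoms: none
Why: 1,2-Hydride reduction takes the α-methylene lactone to the 1,4-diol and the acrylate ester to the allylic alcohol; oxirane, silyl ether and all stereocentres should be untouched at −78 °C.

Step 14
Reactants: 21 tetraol
Product: 23 hydroxy enal lactone (α-methylene 8,12-lactone, 5β-C(=CH2)CHO, 9α-OH, 6β-OSiEt3, (1R)-oxirane), via lactol enal 22 (not isolated)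
Conditions: MnO2 (activated, excess), CH2Cl2, rt
Reagents that add atoms: none
Why: MnO2 oxidises only the two allylic primary alcohols; the C12 aldehyde is trapped by the neighbouring 8α-OH as a lactol (5-exo-trig) that is oxidised on to the α-methylene γ-lactone (oxidative lactonisation), while the C3 aldehyde has no free neighbour (6-O is silylated) and stays as the enal.

Step 15
Reactants: 23 hydroxy enal lactone; 24 angelic acid
Product: 26 9-O-angeloyl 6-O-triethylsilyl ether, via mixed anhydride 25 (not isolated)
Conditions: 24, 2,4,6-Cl3C6H2COCl, Et3N, PhMe, rt; then 23, 70 °C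
Reagents that add atoms: none
Why: Yamaguchi esterification of the only free hydroxyl (9α-OH) through the mixed anhydride, run without DMAP so that the Z-configured angelate should not isomerise to the tiglate; C9 is not inverted.

Step 16
Reactants: 26 9-O-angeloyl 6-O-triethylsilyl ether
Product: 27 target CNP0130022.2, (1R,5R,6S,7S,8R,9S,10R)
Conditions: HF·pyridine, pyridine, THF, 0 °C
Reagents that add atoms: none
Why: Fluoride-mediated cleavage of the triethylsilyl ether buffered with pyridine should free the 6β-OH without opening the oxirane or touching the ester, lactone and enal.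

**Compound list**

1 | methyl 3-methylfuran-2-carboxylate | COC(=O)c1occc1C | starting material
2 | (3-methylfuran-2-yl)methanol | Cc1ccoc1CO | intermediate
3 | 2-[(benzyloxy)methyl]-3-methylfuran | Cc1ccoc1COCc1ccccc1 | intermediate
4 | dimethyl 4-oxoheptanedioate | COC(=O)CCC(=O)CCC(=O)OC | starting material
5 | dimethyl 3,5-dibromo-4-oxoheptanedioate (meso/dl mixture) | COC(=O)CC(Br)C(=O)C(Br)CC(=O)OC | intermediate
6 | oxyallyl cation from 5 (2-oxidoallyl cation with CH2CO2Me on both termini) | COC(=O)CC=C([O-])[CH+]CC(=O)OC | intermediate (not isolated)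
7 | racemic dimethyl 2,2'-[1-(benzyloxymethyl)-7-methyl-3-oxo-8-oxabicyclo[3.2.1]oct-6-ene-2,4-diyl]diacetate, both arms equatorial (trans to the oxygen bridge) | O1[C@]2(COCc3ccccc3)C(C)=C[C@H]1[C@@H](CC(=O)OC)C(=O)[C@H]2CC(=O)OC | intermediate
8 | racemic 6,7-exo-epoxide of 7 (oxirane oxygen cis to the oxygen bridge) | O1[C@]2(COCc3ccccc3)[C@]4(C)O[C@@H]4[C@H]1[C@@H](CC(=O)OC)C(=O)[C@H]2CC(=O)OC | intermediate
9 | ring-contracted bicyclic hemiketal (cyclohexanone C5–C10 with an 8α-O–C1(OH)(CH2OBn)–C10 bridge, 9α-OH, 5β- and 7β-CH2CO2Me, 10β-CH3; anomer mixture) | OC1(COCc2ccccc2)O[C@@H]3[C@@H](CC(=O)OC)C(=O)[C@@H](CC(=O)OC)[C@@]1(C)[C@@H]3O | intermediate (not isolated)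
10 | racemic keto lactone (6-oxo, trans-fused γ-lactone 7β-CH2C(=O)O-8α, 5β-CH2CO2Me, 9α-OH, 10β-CH3, 10α-C(=O)CH2OBn) | O=C1C[C@H]2C(=O)[C@@H](CC(=O)OC)[C@](C)(C(=O)COCc3ccccc3)[C@H](O)[C@@H]2O1 | intermediate
11 | racemic diol (as 10, side chain (1R*)-CH(OH)CH2OBn, syn to 9α-OH) | O=C1C[C@H]2C(=O)[C@@H](CC(=O)OC)[C@](C)([C@@H](O)COCc3ccccc3)[C@H](O)[C@@H]2O1 | intermediate
12 | racemic triol (as 11, side chain (1R*)-CH(OH)CH2OH) | O=C1C[C@H]2C(=O)[C@@H](CC(=O)OC)[C@](C)([C@@H](O)CO)[C@H](O)[C@@H]2O1 | intermediate
13 | primary tosylate of 12 | O=C1C[C@H]2C(=O)[C@@H](CC(=O)OC)[C@](C)([C@@H](O)COS(=O)(=O)c3ccc(C)cc3)[C@H](O)[C@@H]2O1 | intermediate (not isolated)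
14 | racemic oxirane (as 12 with the diol closed to the (1R*)-oxirane) | O=C1C[C@H]2C(=O)[C@@H](CC(=O)OC)[C@](C)([C@@H]3CO3)[C@H](O)[C@@H]2O1 | intermediate
15 | (1R)-oxirane, single enantiomer of 14 | O=C1C[C@H]2C(=O)[C@@H](CC(=O)OC)[C@](C)([C@@H]3CO3)[C@H](O)[C@@H]2O1 | intermediate
16 | 9-O-trimethylsilyl ether of 15 | O=C1C[C@H]2C(=O)[C@@H](CC(=O)OC)[C@](C)([C@@H]3CO3)[C@H](O[Si](C)(C)C)[C@@H]2O1 | intermediate (not isolated)
17 | 6β-O-triethylsilyl 9-O-trimethylsilyl ether (C6 ketone reduced) | O=C1C[C@H]2[C@@H](O[Si](CC)(CC)CC)[C@@H](CC(=O)OC)[C@](C)([C@@H]3CO3)[C@H](O[Si](C)(C)C)[C@@H]2O1 | intermediate (not isolated)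
18 | 6β-O-triethylsilyl ether with free 9α-OH | O=C1C[C@H]2[C@@H](O[Si](CC)(CC)CC)[C@@H](CC(=O)OC)[C@](C)([C@@H]3CO3)[C@H](O)[C@@H]2O1 | intermediate
19 | bis-Mannich base (CH2NMe2 on C11 and on C4, epimer mixture) | O=C1C(CN(C)C)[C@H]2[C@@H](O[Si](CC)(CC)CC)[C@@H](C(CN(C)C)C(=O)OC)[C@](C)([C@@H]3CO3)[C@H](O)[C@@H]2O1 | intermediate (not isolated)
20 | bis-methylene compound (α-methylene lactone and methyl acrylate arm) | O=C1C(=C)[C@H]2[C@@H](O[Si](CC)(CC)CC)[C@@H](C(=C)C(=O)OC)[C@](C)([C@@H]3CO3)[C@H](O)[C@@H]2O1 | intermediate
21 | tetraol (two C(=CH2)CH2OH arms, 8α-OH, 9α-OH, 6β-OSiEt3, oxirane) | OCC(=C)[C@H]1[C@@H](O[Si](CC)(CC)CC)[C@@H](C(=C)CO)[C@](C)([C@@H]2CO2)[C@H](O)[C@@H]1O | intermediate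
22 | lactol enal (C12 lactol on O8, C3 aldehyde; anomer mixture) | OC1C(=C)[C@H]2[C@@H](O[Si](CC)(CC)CC)[C@@H](C(=C)C=O)[C@](C)([C@@H]3CO3)[C@H](O)[C@@H]2O1 | intermediate (not isolated)
23 | hydroxy enal lactone (9α-OH free, 6β-OSiEt3) | O=C1C(=C)[C@H]2[C@@H](O[Si](CC)(CC)CC)[C@@H](C(=C)C=O)[C@](C)([C@@H]3CO3)[C@H](O)[C@@H]2O1 | intermediate
24 | angelic acid, (Z)-2-methylbut-2-enoic acid | C/C=C(/C)C(=O)O | starting material
25 | angelic 2,4,6-trichlorobenzoic mixed anhydride | C/C=C(/C)C(=O)OC(=O)c1c(Cl)cc(Cl)cc1Cl | intermediate (not isolated)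
26 | 9-O-angeloyl 6-O-triethylsilyl ether | O=C1C(=C)[C@H]2[C@@H](O[Si](CC)(CC)CC)[C@@H](C(=C)C=O)[C@](C)([C@@H]3CO3)[C@H](OC(=O)/C(C)=C\C)[C@@H]2O1 | intermediate
27 | target CNP0130022.2, (1R,5R,6S,7S,8R,9S,10R) | C=C1C(=O)O[C@@H]2[C@@H]1[C@@H](O)[C@@H](C(=C)C=O)[C@](C)([C@@H]1CO1)[C@@H]2OC(=O)/C(C)=C\C | target

**Step count and risks**

Total step count: 16. Longest linear sequence: 15 steps (from 1 through steps 1, 2 and 4–16; the branch from 4 joins at step 4).

The three steps most likely to fail:

Step 6. The developing cation at C10 may be intercepted by the carbonyl oxygen of the neighbouring C5 ester arm (six-membered participation) or by a 1,2-hydride shift from C9 instead of the ring-bond shift. The fallback ties that arm back before the contraction. Alcohol 2 is used in place of ether 3 and combined with 5 as in step 4; the free CH2OH then closes a δ-lactone onto the adjacent ester arm (DBU) to give tricyclic lactone F1. mCPBA should give exo-epoxide F2, and Sc(OTf)3/H2O followed by TsOH should effect the same shift, the arm now held away from C10, to give keto bis-lactone F3 (γ-lactone on O8 and a seven-membered lactone from C3 to the oxygen on C2). Narasaka–Prasad reduction as in step 7 should give hydroxy bis-lactone F4, and TsOH in MeOH opens the seven-membered lactone to the methyl ester, which returns to the route at triol 12 (steps 2 and 8 are then not needed).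

Step 4. The ester-flanked oxyallyl cation may lose a proton to give an enone before it is trapped, and control of the arm configuration may be incomplete.

Step 11. The C6 alkoxide may close onto the C5 ester before it is silylated, or hydride transfer to the hindered ketone may be slow enough for the lactone to be attacked. The fallback avoids the alkoxide altogether: trimethylsilyl ether 16 is isolated, the C6 ketone is hydrosilylated with Et3SiH and RhCl(PPh3)3 (equatorial delivery for the same steric reason) to give bis-silyl ether 17 directly, and citric acid in MeOH then gives 18; no new compound is made.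

**Further compounds**

F1 | step 6 | racemic tricyclic lactone (cycloadduct of 2 and 6 with the bridgehead CH2O closed as δ-lactone onto the adjacent arm; second arm CH2CO2Me equatorial) | O1[C@@]23COC(=O)C[C@@H]2C(=O)[C@H](CC(=O)OC)[C@@H]1C=C3C
F2 | step 6 | racemic exo-epoxide of F1 | O1[C@@]23COC(=O)C[C@@H]2C(=O)[C@H](CC(=O)OC)[C@@H]1[C@H]4O[C@@]34C
F3 | step 6 | racemic keto bis-lactone (γ-lactone on O8; seven-membered lactone C5–CH2–C(=O)–O–CH2–C1(=O)–C10; 9α-OH) | O=C1C[C@H]2C(=O)[C@H]3CC(=O)OCC(=O)[C@]3(C)[C@H](O)[C@@H]2O1
F4 | step 6 | racemic hydroxy bis-lactone (F3 with C1 reduced to the (1R*)-carbinol) | O=C1C[C@H]2C(=O)[C@H]3CC(=O)OC[C@H](O)[C@]3(C)[C@H](O)[C@@H]2O1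
F0 | step 11 | none | none
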